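**Plan**

Numbering (daucane): C1 = quaternary C(Me) at the ring fusion, C2/C3 = ring CH2, C4 = C(OH)(iPr), C5 = ring-fusion CH, C6 = CH–O(anisoyl), C7 = CH2, C8(Me)=C9, C10 = CH2.
Retrosynthetic cuts, in order: the C6–O acyl bond; the C4–isopropyl bond; C3–C4 (five-membered ring, aldehyde C4 onto a vinyl group on C1); C8=C9 (seven-membered ring); C5–C1 together with an allylic ester C–O bond (sigmatropic).
Forward: an open-chain triene diol is assembled, the seven-membered ring is closed first at C8=C9 by olefin metathesis, the five-membered ring is then closed trans-fused by rhodium hydroacylation, and isopropyl addition and acylation finish.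
Feature that allows the ring closure: C8(Me)=C9H is the only ring olefin and lies between C7H2 and C10H2, so it maps onto a 2-methylallyl arm on carbinol C6 and an allyl arm on quaternary C1; the third olefin of the precursor (vinyl on C1) is too hindered to take part and is kept for the five-membered ring.
Stereochemistry: C6 is bought; C5 and the quaternary C1 are set together, anti to O6, in one chelated dianionic Ireland–Claisen rearrangement; C4 is set last by addition to the trans-fused ketone on the face away from the axial C1 methyl.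

Key step: step 6

Remark: ethyl (3R)-4-chloro-3-hydroxybutanoate is taken as enantiopure commercial material; its stereocenter is the only external source of chirality in the route.

**Route**

Step 1
Reactants: 1 pent-1-en-4-yne
Product: 3 (2E)-3-methylhexa-2,5-dien-1-ol, via alkenyldimethylalane 2 (not isolated)
Conditions: Me3Al (2 equiv), Cp2ZrCl2 (20 mol %), ClCH2CH2Cl, rt; then n-BuLi, (CH2O)n, THF, −78 °C to rt; aq. HCl
Reagents that add atoms: trimethylaluminium C[Al](C)C; formaldehyde (from paraformaldehyde) C=O
Why: Zirconium-catalysed syn-carboalumination of the terminal alkyne (Negishi carboalumination) should put methyl on the internal carbon cis to aluminium, and hydroxymethylation of the derived alanate with retention should give the E trisubstituted allylic alcohol, the terminal alkene being far slower to carbometalate.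

Step 2
Reactants: 4 ethyl (3R)-4-chloro-3-hydroxybutanoate
Product: 5 ethyl 2-[(2R)-oxiran-2-yl]acetate
Conditions: Ag2O, 1,2-dimethoxyethane, 60 °C
Reagents that add atoms: none
Why: Silver-assisted intramolecular Williamson etherification should close the epoxide by displacing chloride at the primary carbon without the base that would cause elimination to the crotonate, and the carbinol stereocenter is not touched.

Step 3
Reactants: 5 ethyl 2-[(2R)-oxiran-2-yl]acetate
Product: 6 ethyl (3S)-3-hydroxy-5-methylhex-5-enoate
Conditions: CH2=C(CH3)MgBr (1.5 equiv), CuI (10 mol %), THF, −40 °C; aq. NH4Cl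
Reagents that add atoms: isopropenylmagnesium bromide CC(=C)[Mg]Br
Why: Copper-catalysed SN2 opening of the terminal epoxide by the alkenyl Grignard reagent should occur at the CH2 terminus faster than attack on the ester at low temperature, so the stereocenter is carried over unchanged (only its descriptor changes).

Step 4
Reactants: 6 ethyl (3S)-3-hydroxy-5-methylhex-5-enoate; 3 (2E)-3-methylhexa-2,5-dien-1-ol
Product: 7 (2E)-3-methylhexa-2,5-dien-1-yl (3S)-3-hydroxy-5-methylhex-5-enoate
Conditions: 3 (2.5 equiv, excess recovered), Ti(OEt)4 (20 mol %), toluene, 100 °C, EtOH distilled off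
Reagents that add atoms: none
Why: Titanate-mediated transesterification is neutral enough to exchange the ethyl ester for the allylic alcohol without dehydration or retro-aldol cleavage of the β-hydroxy ester and without moving the skipped diene.

Step 5
Reactants: 7 (2E)-3-methylhexa-2,5-dien-1-yl (3S)-3-hydroxy-5-methylhex-5-enoate
Product: 10 (2R,3S)-5-methyl-2-[(3S)-3-methylhexa-1,5-dien-3-yl]hex-5-ene-1,3-diol, via dilithium enolate alkoxide 8 (not isolated), via lithium carboxylate 9 (not isolated)
Conditions: LiN(iPr)2 (2.4 equiv), THF, −78 °C to 50 °C; then LiAlH4, THF, reflux; aq. KNaC4H4O6 (potassium sodium tartrate)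
Reagents that add atoms: none
Why: In this dianionic Ireland–Claisen rearrangement the lithium chelate fixes the enolate geometry (O–Li cis to C6) and shields the face syn to the C7 arm, so the chair transition state with the E allyl terminus (methyl axial, allyl equatorial) should set C5 and the quaternary C1 together, anti to O6 as in Fráter–Seebach alkylations, before LiAlH4 reduces the carboxylate in the same flask.

Step 6
Reactants: 10 (2R,3S)-5-methyl-2-[(3S)-3-methylhexa-1,5-dien-3-yl]hex-5-ene-1,3-diol
Product: 11 (1S,6S,7R)-6-ethenyl-7-(hydroxymethyl)-3,6-dimethylcyclohept-3-en-1-ol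
Conditions: (H2IMes)(PCy3)Cl2Ru=CHPh (second-generation Grubbs catalyst, 5 mol %), CH2Cl2 (2 mM), 40 °C
Reagents that add atoms: none
Why: The ruthenium benzylidene loads onto the unhindered allyl olefin (C9), the new alkylidene adds across the 1,1-disubstituted C8 olefin to a ruthenacyclobutane, and cycloreversion releases the C8=C9 olefin and, after turnover, ethene (closest known reaction type: ring-closing metathesis of a 1,8-diene to a trisubstituted cycloalkene). The seven-membered ring is closed by joining the two terminal olefin carbons of the nona-1,8-diene unit C9/C10/C1/C5/C6/C7/C8, and the ring enforces the Z olefin. No stereocenter is formed, and C1, C5 and C6 are not touched. The step needs selection among three olefins and ring closure over oligomerization: the vinyl group on quaternary C1 should not be loaded by ruthenium at a useful rate and could only give a cyclobutene with the C9 alkylidene, the 2-methylallyl olefin is loaded slowly but is a good intramolecular acceptor, and the gem-disubstituted C1 together with high dilution favours cyclization. The free hydroxyls are tolerated by this catalyst.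

Step 7
Reactants: 11 (1S,6S,7R)-6-ethenyl-7-(hydroxymethyl)-3,6-dimethylcyclohept-3-en-1-ol
Product: 12 (1S,2S,7S)-7-ethenyl-2-hydroxy-4,7-dimethylcyclohept-4-ene-1-carbaldehyde
Conditions: TEMPO (10 mol %), PhI(OAc)2 (1.1 equiv), CH2Cl2, rt
Reagents that add atoms: none
Why: Oxoammonium (TEMPO) oxidation should take the primary alcohol in preference to the secondary one and stop at the aldehyde under near-neutral conditions that should not epimerize C5 or cleave the β-hydroxy aldehyde.

Step 8
Reactants: 12 (1S,2S,7S)-7-ethenyl-2-hydroxy-4,7-dimethylcyclohept-4-ene-1-carbaldehyde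
Product: 13 (3aR,8S,8aS)-8-hydroxy-3a,6-dimethyl-3,3a,4,7,8,8a-hexahydroazulen-1(2H)-one (trans-fused; ketone at C4, hydroxyl at C6)
Conditions: [Rh(nbd)(dppe)]BF4 (5 mol %, freed with H2), CH2Cl2, rt
Reagents that add atoms: none
Why: In this rhodium-catalysed intramolecular hydroacylation of a 4-pentenal, insertion into the formyl C–H bond, anti-Markovnikov hydrometalation of the only terminal olefin and C–C reductive elimination from the six-membered acyl rhodacycle should give the cyclopentanone, and because C5 and C1 are not touched their trans arrangement becomes the trans ring fusion.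

Step 9
Reactants: 13 (3aR,8S,8aS)-8-hydroxy-3a,6-dimethyl-3,3a,4,7,8,8a-hexahydroazulen-1(2H)-one
Product: 14 (3R,3aS,4S,8aR)-6,8a-dimethyl-3-(propan-2-yl)-1,2,3,3a,4,5,8,8a-octahydroazulene-3,4-diol
Conditions: iPrMgCl (3 equiv), CeCl3 (3 equiv, dried), THF, −78 °C; aq. NH4Cl
Reagents that add atoms: isopropylmagnesium chloride CC(C)[Mg]Cl
Why: The weakly basic organocerium reagent should undergo 1,2-addition rather than enolization, reduction or β-elimination, and attack is expected on the α face of the trans-fused cyclopentanone, away from the axial C1 methyl and the C5–C6 bond, which puts isopropyl α and hydroxyl β at C4.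

Step 10
Reactants: 14 (3R,3aS,4S,8aR)-6,8a-dimethyl-3-(propan-2-yl)-1,2,3,3a,4,5,8,8a-octahydroazulene-3,4-diol
Product: 15 fertidin, [(3R,3aS,4S,8aR)-3-hydroxy-6,8a-dimethyl-3-(propan-2-yl)-1,2,3,3a,4,5,8,8a-octahydroazulen-4-yl] 4-methoxybenzoate
Conditions: 4-MeOC6H4COCl (1.5 equiv), Et3N, DMAP (20 mol %), CH2Cl2, 0 °C to rt
Reagents that add atoms: 4-methoxybenzoyl chloride COc1ccc(cc1)C(Cl)=O
Why: DMAP-catalysed acylation should esterify the secondary C6 hydroxyl while the tertiary C4 hydroxyl is too hindered to react, with no stereocenter affected.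

**Compound list**

1 | pent-1-en-4-yne | C=CCC#C | starting material
2 | dimethyl[(1E)-2-methylpenta-1,4-dien-1-yl]alane | C=CC/C(C)=C/[Al](C)C | intermediate
3 | (2E)-3-methylhexa-2,5-dien-1-ol | C=CC/C(C)=C/CO | intermediate
4 | ethyl (3R)-4-chloro-3-hydroxybutanoate | CCOC(=O)C[C@@H](O)CCl | starting material
5 | ethyl 2-[(2R)-oxiran-2-yl]acetate | CCOC(=O)C[C@@H]1CO1 | intermediate
6 | ethyl (3S)-3-hydroxy-5-methylhex-5-enoate | CCOC(=O)C[C@@H](O)CC(C)=C | intermediate
7 | (2E)-3-methylhexa-2,5-dien-1-yl (3S)-3-hydroxy-5-methylhex-5-enoate | C=CC/C(C)=C/COC(=O)C[C@@H](O)CC(C)=C | intermediate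
8 | chelated dilithium enolate alkoxide of 7 (O–Li cis to C6) | C=CC/C(C)=C/CO/C(O[Li])=C/[C@@H](O[Li])CC(C)=C | intermediate
9 | dilithium salt of (2S,3S)-3-hydroxy-5-methyl-2-[(3S)-3-methylhexa-1,5-dien-3-yl]hex-5-enoic acid | [Li]OC(=O)[C@H]([C@@H](O[Li])CC(C)=C)[C@@](C)(CC=C)C=C | intermediate
10 | (2R,3S)-5-methyl-2-[(3S)-3-methylhexa-1,5-dien-3-yl]hex-5-ene-1,3-diol | OC[C@H]([C@@H](O)CC(C)=C)[C@@](C)(CC=C)C=C | intermediate
11 | (1S,6S,7R)-6-ethenyl-7-(hydroxymethyl)-3,6-dimethylcyclohept-3-en-1-ol | OC[C@@H]1[C@@H](O)CC(C)=CC[C@@]1(C)C=C | intermediate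
12 | (1S,2S,7S)-7-ethenyl-2-hydroxy-4,7-dimethylcyclohept-4-ene-1-carbaldehyde | O=C[C@@H]1[C@@H](O)CC(C)=CC[C@@]1(C)C=C | intermediate
13 | (3aR,8S,8aS)-8-hydroxy-3a,6-dimethyl-3,3a,4,7,8,8a-hexahydroazulen-1(2H)-one | O=C1CC[C@]2(C)CC=C(C)C[C@H](O)[C@@H]12 | intermediate
14 | (3R,3aS,4S,8aR)-6,8a-dimethyl-3-(propan-2-yl)-1,2,3,3a,4,5,8,8a-octahydroazulene-3,4-diol | CC(C)[C@]1(O)CC[C@]2(C)CC=C(C)C[C@H](O)[C@@H]12 | intermediate
15 | fertidin | COc1ccc(C(=O)O[C@H]2CC(C)=CC[C@@]3(C)CC[C@@](O)(C(C)C)[C@H]23)cc1 | target

**Count**

Total steps: 10. Longest linear sequence: 9 steps (4 to 15, steps 2 to 10).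

**Steps most likely to fail**

Step 5. Retro-aldol fragmentation or β-elimination of the dianion on warming may outrun the sigmatropic shift, and incomplete chelation would erode the facial control. The fallback sets out from 7 and comes back at 10, and it replaces chelation control by a protected hydroxyl and a geometry-defined silyl ketene acetal. Compound 7 is silylated (TBSCl, imidazole, DMF) to the (2E)-3-methylhexa-2,5-dien-1-yl (3S)-3-silyloxy ester F1. Enolization with LiN(iPr)2 in THF/DMPU at −78 °C with TBSCl present from the start, then warming to rt and mild acidic work-up, should give the Ireland–Claisen acid F2; the enolate geometry formed in DMPU (silyloxy cis to C6) stands in for the chelate, and any minor diastereomer is removed at the next stage. LiAlH4 in THF reduces the acid to the primary alcohol F3, and Bu4NF in THF removes the silyl group to give 10.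

Step 8. Decarbonylation at rhodium or migration of the olefin may compete with closure of the trans-fused five-membered ring. The fallback sets out from 12 and comes back at 13, and it builds the C3–C4 bond by metathesis instead. Vinylmagnesium bromide (THF, −78 °C) adds to the aldehyde to give the allylic alcohol F4 as a mixture of carbinol epimers. (H2IMes)(PCy3)Cl2Ru=CHPh then closes the cyclopentene between the two remaining terminal vinyl groups, where the alkylidene is loaded on the allylic-alcohol vinyl and the hindered vinyl only has to act as intramolecular acceptor, to give the bicyclic cyclopentenol F5. MnO2 (CH2Cl2) oxidizes only the allylic hydroxyl to the enone F6, and conjugate reduction with [(Ph3P)CuH]6 in toluene gives 13.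

Step 9. Enolization of the ketone, β-hydride transfer from the secondary alkyl nucleophile or β-elimination of the C6 alkoxide may take the place of addition. The fallback sets out from 13 and comes back at 14, and it uses an sp2 nucleophile without a transferable β-hydride followed by a selective hydrogenation. CH2=C(CH3)MgBr/CeCl3 (THF, −78 °C) should add from the same α face to give the isopropenyl carbinol F7, and H2 with (PPh3)3RhCl in benzene should saturate only the 1,1-disubstituted olefin, leaving the trisubstituted ring olefin, to give 14.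

**Further compounds**

F1 | step 5 | (2E)-3-methylhexa-2,5-dien-1-yl (3S)-3-[tert-butyl(dimethyl)silyl]oxy-5-methylhex-5-enoate | C=CC/C(C)=C/COC(=O)C[C@@H](O[Si](C)(C)C(C)(C)C)CC(C)=C
F2 | step 5 | (2S,3S)-3-[tert-butyl(dimethyl)silyl]oxy-5-methyl-2-[(3S)-3-methylhexa-1,5-dien-3-yl]hex-5-enoic acid | OC(=O)[C@H]([C@@H](O[Si](C)(C)C(C)(C)C)CC(C)=C)[C@@](C)(CC=C)C=C
F3 | step 5 | (2R,3S)-3-[tert-butyl(dimethyl)silyl]oxy-5-methyl-2-[(3S)-3-methylhexa-1,5-dien-3-yl]hex-5-en-1-ol | OC[C@H]([C@@H](O[Si](C)(C)C(C)(C)C)CC(C)=C)[C@@](C)(CC=C)C=C
F4 | step 8 | (1S,6S,7S)-6-ethenyl-7-(1-hydroxyprop-2-en-1-yl)-3,6-dimethylcyclohept-3-en-1-ol (both carbinol epimers) | C=CC(O)[C@@H]1[C@@H](O)CC(C)=CC[C@@]1(C)C=C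
F5 | step 8 | (3aS,8S,8aS)-3a,6-dimethyl-1,3a,4,7,8,8a-hexahydroazulene-1,8-diol (both C1 epimers) | OC1C=C[C@]2(C)CC=C(C)C[C@H](O)[C@@H]12
F6 | step 8 | (3aS,8S,8aS)-8-hydroxy-3a,6-dimethyl-4,7,8,8a-tetrahydroazulen-1(3aH)-one | O=C1C=C[C@]2(C)CC=C(C)C[C@H](O)[C@@H]12
F7 | step 9 | (3S,3aS,4S,8aR)-6,8a-dimethyl-3-(prop-1-en-2-yl)-1,2,3,3a,4,5,8,8a-octahydroazulene-3,4-diol | CC(=C)[C@]1(O)CC[C@]2(C)CC=C(C)C[C@H](O)[C@@H]12
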